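**Plan** (chain numbered C1 = carboxyl carbon to C16 = benzylic CH2; ring oxygens O1 on C6 and O2 on C3)

- Cuts: unmasking at C3 (OMe to OH) and C1 (ester to acid); the O1–C6 bond of the 1,2-dioxane (with C5–Hg, later C5–H); the C3–OOH bond; C2–C3 (diazoacetate homologation); C6–C7 (sp2–sp3 coupling); C9–C10 (Grignard coupling).
- Forward: the open chain is joined first (C9–C10, then C6–C7, then C2–C3). The 1,2-dioxane, the only ring that is made, is closed last at O1–C6.
- Enabling feature: C6 is a fully substituted peroxide carbon next to an unsubstituted C5H2 and 1,3 to the C4 methyl stereocentre. A (5E)-C5=C6 alkene lying 6-endo to a hydroperoxide on the ketal carbon C3 can therefore be closed by anti peroxymercuration, and the mercury on C5 reduced off.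
- Stereochemistry: C4 comes from methyl (S)-3-hydroxy-2-methylpropanoate and C8 from (S)-1-bromo-3-chloro-2-methylpropane. C6 comes from the E alkene geometry (syn hydrozirconation, retentive couplings), relayed from C4 by allylic 1,3-strain in the anti addition. C3 is set by anomeric equilibration of the hemiketal.

Key step: step 12

Remark: C3 is a peroxy hemiketal carbon that equilibrates through the open γ-hydroperoxy β-keto acid. Its (3S) configuration (axial OH, equatorial CH2CO2H, both carbon arms at C4 and C6 equatorial) is taken to be the thermodynamic one.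

**Step 1**
Reactants: 1 methyl (S)-3-hydroxy-2-methylpropanoate
Product: 2 methyl (S)-3-[(tert-butyldimethylsilyl)oxy]-2-methylpropanoate
Conditions: TBSCl, imidazole, DMF, 0 °C to rt
Reagents that add atoms: tert-butyldimethylsilyl chloride, CC(C)(C)[Si](C)(C)Cl
Why: Standard silylation of a primary alcohol; the stereocentre is not touched.

**Step 2**
Reactants: 2 methyl (S)-3-[(tert-butyldimethylsilyl)oxy]-2-methylpropanoate
Product: 3 (S)-3-[(tert-butyldimethylsilyl)oxy]-2-methylpropanal
Conditions: i-Bu2AlH (1.1 equiv), CH2Cl2, −78 °C; aq potassium sodium tartrate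
Reagents that add atoms: none
Why: Low-temperature half-reduction of the ester should stop at the aluminium hemiacetal and release the aldehyde on work-up; it is used crude so that the α-stereocentre is kept.

**Step 3**
Reactants: 3 (S)-3-[(tert-butyldimethylsilyl)oxy]-2-methylpropanal
Product: 4 (R)-tert-butyl[(4,4-dibromo-2-methylbut-3-en-1-yl)oxy]dimethylsilane
Conditions: CBr4, PPh3, CH2Cl2, 0 °C
Reagents that add atoms: carbon tetrabromide, BrC(Br)(Br)Br
Why: First stage of the Corey–Fuchs reaction, a Wittig-type dibromoolefination under neutral conditions that should leave the α-stereocentre intact.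

**Step 4**
Reactants: 4 (R)-tert-butyl[(4,4-dibromo-2-methylbut-3-en-1-yl)oxy]dimethylsilane
Product: 6 (R)-tert-butyldimethyl[(2-methylpent-3-yn-1-yl)oxy]silane, via lithium acetylide 5 (not isolated)
Conditions: n-BuLi (2.1 equiv), THF, −78 °C; then MeI, −78 °C to rt
Reagents that add atoms: iodomethane, CI
Why: Second stage of the Corey–Fuchs reaction (bromine–lithium exchange, α-elimination with 1,2-shift, deprotonation), with the acetylide methylated in the same flask.

**Step 5**
Reactants: 6 (R)-tert-butyldimethyl[(2-methylpent-3-yn-1-yl)oxy]silane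
Product: 8 (R,E)-tert-butyl[(4-iodo-2-methylpent-3-en-1-yl)oxy]dimethylsilane, via alkenylzirconocene chloride 7 (not isolated)
Conditions: Cp2Zr(H)Cl (2.5 equiv), THF, 50 °C; then I2, THF, 0 °C
Reagents that add atoms: iodine, II
Why: Hydrozirconation adds H and Zr syn, with Zr settling on the methyl-bearing alkyne carbon after equilibration, and iodinolysis with retention should give the E vinyl iodide (C4 arm cis to the methyl group).

**Step 6**
Reactants: 9 (7-bromoheptyl)benzene, 10 (S)-1-bromo-3-chloro-2-methylpropane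
Product: 12 (R)-1-chloro-2-methyl-10-phenyldecane, via (7-phenylheptyl)magnesium bromide 11 (not isolated)
Conditions: Mg, THF, 40 °C; then 10, Li2CuCl4 (3 mol %), THF, −10 °C to rt
Reagents that add atoms: none
Why: Copper-catalysed sp3–sp3 coupling of a Grignard reagent (Kochi type) should replace bromide selectively over chloride; the stereocentre is not involved, and the descriptor changes only because the priorities change.

**Step 7**
Reactants: 12 (R)-1-chloro-2-methyl-10-phenyldecane, 8 (R,E)-tert-butyl[(4-iodo-2-methylpent-3-en-1-yl)oxy]dimethylsilane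
Product: 15 tert-butyldimethyl{[(2R,3E,6R)-2,4,6-trimethyl-14-phenyltetradec-3-en-1-yl]oxy}silane, via alkylmagnesium chloride 13 (not isolated), via alkylzinc chloride 14 (not isolated)
Conditions: 12, Mg, THF, reflux; ZnCl2, THF, 0 °C; then 8, Pd(PPh3)4 (5 mol %), THF, rt to 45 °C
Reagents that add atoms: none
Why: Negishi sp3–sp2 coupling should proceed with retention of the alkene geometry and tolerates the silyl ether; neither stereocentre takes part.

**Step 8**
Reactants: 15 tert-butyldimethyl{[(2R,3E,6R)-2,4,6-trimethyl-14-phenyltetradec-3-en-1-yl]oxy}silane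
Product: 16 (2R,3E,6R)-2,4,6-trimethyl-14-phenyltetradec-3-en-1-ol
Conditions: TBAF, THF, 0 °C to rt
Reagents that add atoms: none
Why: Fluoride cleavage of a primary silyl ether.

**Step 9**
Reactants: 16 (2R,3E,6R)-2,4,6-trimethyl-14-phenyltetradec-3-en-1-ol
Product: 17 (2R,3E,6R)-2,4,6-trimethyl-14-phenyltetradec-3-enal
Conditions: Dess–Martin periodinane, CH2Cl2, 0 °C; used at once
Reagents that add atoms: none
Why: Dess–Martin oxidation is near neutral and should give the β,γ-unsaturated aldehyde without epimerization or alkene migration if it is not stored.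

**Step 10**
Reactants: 17 (2R,3E,6R)-2,4,6-trimethyl-14-phenyltetradec-3-enal, 18 ethyl diazoacetate
Product: 19 ethyl (4R,5E,8R)-4,6,8-trimethyl-3-oxo-16-phenylhexadec-5-enoate
Conditions: SnCl2 (10 mol %), CH2Cl2, rt
Reagents that add atoms: none
Why: Roskamp homologation (Lewis-acid addition of the diazo ester to the aldehyde, 1,2-hydride shift with loss of N2) should give the β-keto ester directly and is known to keep α-stereocentres.

**Step 11**
Reactants: 19 ethyl (4R,5E,8R)-4,6,8-trimethyl-3-oxo-16-phenylhexadec-5-enoate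
Product: 20 ethyl (4R,5E,8R)-3-hydroperoxy-3-methoxy-4,6,8-trimethyl-16-phenylhexadec-5-enoate (both C3 epimers)
Conditions: urea–hydrogen peroxide, Sc(OTf)3 (10 mol %), MeOH, 0 °C to rt
Reagents that add atoms: hydrogen peroxide, OO; methanol, CO
Why: Lewis-acid perketalization of a ketone with H2O2 in methanol should give the α-methoxy hydroperoxide; the β-keto ester enolizes toward C2, which should spare C4, and the alkene is inert to H2O2 here.

**Step 12**
Reactants: 20 ethyl (4R,5E,8R)-3-hydroperoxy-3-methoxy-4,6,8-trimethyl-16-phenylhexadec-5-enoate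
Product: 22 ethyl 2-[(4R,6S)-3-methoxy-4,6-dimethyl-6-[(R)-2-methyl-10-phenyldecyl]-1,2-dioxan-3-yl]acetate (both C3 epimers), via acetoxymercurio dioxane 21 (not isolated)
Conditions: Hg(OAc)2, CH2Cl2, 0 °C; then NaBH4, aq NaOH, 0 °C
Reagents that add atoms: none
Why: Divalent mercury adds to the C5=C6 alkene to give a bridged mercurinium ion, which the terminal oxygen of the C3 hydroperoxide opens at the tertiary carbon C6 from the opposite face; NaBH4 then cleaves the C5–Hg bond in a radical chain to leave C5H2. This is a cycloperoxymercuration–demercuration of an unsaturated α-alkoxy hydroperoxide, the established way from such hydroperoxides to alkoxy-1,2-dioxanes. The ring closes in the 6-endo-trig mode, O1 to C6, through a chair-like arrangement. C6 is set by the anti addition to the E alkene, whose C6 methyl group is cis to C4: allylic 1,3-strain holds C4–H in the alkene plane and places the C3 arm with its hydroperoxide on one face, so the C6 methyl group should end axial and syn to C4–H with the decyl arm and the C4 methyl group equatorial, which is the (4R,6S) relationship. The C5 centre is erased on reduction, and C3 stays an epimer mixture that is levelled in step 13. Regioselectivity (6-endo over 5-exo) needs Markovnikov opening, secured by the fully substituted alkene carbon at C6, and chemoselectivity needs C3 masked, secured by the methyl ketal, which also withstands the borohydride.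

**Step 13**
Reactants: 22 ethyl 2-[(4R,6S)-3-methoxy-4,6-dimethyl-6-[(R)-2-methyl-10-phenyldecyl]-1,2-dioxan-3-yl]acetate
Product: 24 2-[(3S,4R,6S)-3-hydroxy-4,6-dimethyl-6-[(R)-2-methyl-10-phenyldecyl]-1,2-dioxan-3-yl]acetic acid, via methyl ketal acid 23 (not isolated)
Conditions: LiOH, THF/H2O, 0 °C; then aq HCl to pH 1, rt
Reagents that add atoms: lithium hydroxide, [Li+].[OH-]; water, O
Why: Saponification, then acid-catalysed exchange of the ketal methoxy group for hydroxyl (peroxyketals of this kind are cleaved by dilute aqueous acid) through the ring–chain equilibrium, should settle the hemiketal as the anomerically favoured (3S) isomer.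

**Compound list**

1 | methyl (S)-3-hydroxy-2-methylpropanoate | C[C@@H](CO)C(=O)OC | starting material
2 | methyl (S)-3-[(tert-butyldimethylsilyl)oxy]-2-methylpropanoate | C[C@@H](CO[Si](C)(C)C(C)(C)C)C(=O)OC | intermediate
3 | (S)-3-[(tert-butyldimethylsilyl)oxy]-2-methylpropanal | C[C@@H](CO[Si](C)(C)C(C)(C)C)C=O | intermediate
4 | (R)-tert-butyl[(4,4-dibromo-2-methylbut-3-en-1-yl)oxy]dimethylsilane | C[C@@H](CO[Si](C)(C)C(C)(C)C)C=C(Br)Br | intermediate
5 | [(R)-4-[(tert-butyldimethylsilyl)oxy]-3-methylbut-1-yn-1-yl]lithium | C[C@@H](CO[Si](C)(C)C(C)(C)C)C#C[Li] | intermediate (not isolated)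
6 | (R)-tert-butyldimethyl[(2-methylpent-3-yn-1-yl)oxy]silane | C[C@@H](CO[Si](C)(C)C(C)(C)C)C#CC | intermediate
7 | chloro[(R,E)-5-[(tert-butyldimethylsilyl)oxy]-4-methylpent-2-en-2-yl]bis(cyclopentadienyl)zirconium | C[C@@H](CO[Si](C)(C)C(C)(C)C)/C=C(\C)[Zr](Cl)(C1C=CC=C1)C1C=CC=C1 | intermediate (not isolated)
8 | (R,E)-tert-butyl[(4-iodo-2-methylpent-3-en-1-yl)oxy]dimethylsilane | C[C@@H](CO[Si](C)(C)C(C)(C)C)/C=C(\C)I | intermediate
9 | (7-bromoheptyl)benzene | BrCCCCCCCc1ccccc1 | starting material
10 | (S)-1-bromo-3-chloro-2-methylpropane | C[C@@H](CCl)CBr | starting material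
11 | (7-phenylheptyl)magnesium bromide | Br[Mg]CCCCCCCc1ccccc1 | intermediate (not isolated)
12 | (R)-1-chloro-2-methyl-10-phenyldecane | C[C@@H](CCl)CCCCCCCCc1ccccc1 | intermediate
13 | [(R)-2-methyl-10-phenyldecyl]magnesium chloride | C[C@@H](C[Mg]Cl)CCCCCCCCc1ccccc1 | intermediate (not isolated)
14 | chloro[(R)-2-methyl-10-phenyldecyl]zinc | C[C@@H](C[Zn]Cl)CCCCCCCCc1ccccc1 | intermediate (not isolated)
15 | tert-butyldimethyl{[(2R,3E,6R)-2,4,6-trimethyl-14-phenyltetradec-3-en-1-yl]oxy}silane | C[C@@H](CO[Si](C)(C)C(C)(C)C)/C=C(\C)C[C@H](C)CCCCCCCCc1ccccc1 | intermediate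
16 | (2R,3E,6R)-2,4,6-trimethyl-14-phenyltetradec-3-en-1-ol | C[C@@H](CO)/C=C(\C)C[C@H](C)CCCCCCCCc1ccccc1 | intermediate
17 | (2R,3E,6R)-2,4,6-trimethyl-14-phenyltetradec-3-enal | C[C@@H](C=O)/C=C(\C)C[C@H](C)CCCCCCCCc1ccccc1 | intermediate
18 | ethyl diazoacetate | CCOC(=O)C=[N+]=[N-] | starting material
19 | ethyl (4R,5E,8R)-4,6,8-trimethyl-3-oxo-16-phenylhexadec-5-enoate | CCOC(=O)CC(=O)[C@H](C)/C=C(\C)C[C@H](C)CCCCCCCCc1ccccc1 | intermediate
20 | ethyl (4R,5E,8R)-3-hydroperoxy-3-methoxy-4,6,8-trimethyl-16-phenylhexadec-5-enoate (both C3 epimers) | CCOC(=O)CC(OC)(OO)[C@H](C)/C=C(\C)C[C@H](C)CCCCCCCCc1ccccc1 | intermediate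
21 | ethyl 2-[(4S,5R,6S)-5-(acetoxymercurio)-3-methoxy-4,6-dimethyl-6-[(R)-2-methyl-10-phenyldecyl]-1,2-dioxan-3-yl]acetate (both C3 epimers) | C[C@H](CCCCCCCCc1ccccc1)C[C@@]1(C)[C@H]([Hg]OC(C)=O)[C@@H](C)C(OC)(CC(=O)OCC)OO1 | intermediate (not isolated)
22 | ethyl 2-[(4R,6S)-3-methoxy-4,6-dimethyl-6-[(R)-2-methyl-10-phenyldecyl]-1,2-dioxan-3-yl]acetate (both C3 epimers) | C[C@H](CCCCCCCCc1ccccc1)C[C@@]1(C)C[C@@H](C)C(OC)(CC(=O)OCC)OO1 | intermediate
23 | 2-[(4R,6S)-3-methoxy-4,6-dimethyl-6-[(R)-2-methyl-10-phenyldecyl]-1,2-dioxan-3-yl]acetic acid (both C3 epimers) | C[C@H](CCCCCCCCc1ccccc1)C[C@@]1(C)C[C@@H](C)C(OC)(CC(=O)O)OO1 | intermediate (not isolated)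
24 | 2-[(3S,4R,6S)-3-hydroxy-4,6-dimethyl-6-[(R)-2-methyl-10-phenyldecyl]-1,2-dioxan-3-yl]acetic acid | C[C@H](CCCCCCCCc1ccccc1)C[C@@]1(C)C[C@@H](C)[C@](O)(CC(=O)O)OO1 | target

**Step count and risks**

Total step count: 13. Longest linear sequence: 12 steps (steps 1 to 5, then 7 to 13); step 6 is the one-step side branch.

Steps most likely to fail:

1. Step 12. Facial control may be lost if the mercurinium ion opens to a free tertiary cation before it is captured. Capture at C5 (5-exo) may compete. During demercuration the C5 radical may attack the neighbouring O–O bond (epoxide formation with ring opening). Fallback: the ring is closed at O2–C3 instead, from a C6 hydroperoxide, at the price of C6 control. It sets out from 19. Hydroperoxysilylation of the trisubstituted alkene (Mukaiyama–Isayama reaction: Co(acac)2, O2, Et3SiH, 1,2-dichloroethane, rt) should give ethyl (4R,8R)-4,6,8-trimethyl-3-oxo-16-phenyl-6-[(triethylsilyl)peroxy]hexadecanoate F1 as both C6 epimers. HF·pyridine in THF frees the hydroperoxide, which should close onto the C3 ketone to ethyl 2-[(3S,4R,6S)-3-hydroxy-4,6-dimethyl-6-[(R)-2-methyl-10-phenyldecyl]-1,2-dioxan-3-yl]acetate F2, separated from its 6R epimer by chromatography. LiOH in THF/H2O and mild acidification then bring the route back at 24.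

2. Step 11. Acid may promote enolization toward C4 (loss of configuration, migration of the alkene into conjugation). The C3 oxocarbenium ion may be diverted to the conjugated β-methoxy enoate. The new hydroperoxide may attack the ester carbonyl. Fallback: the enol ether is made on purpose and used as a Michael acceptor. It sets out from 19. O-Methylation with trimethylsilyldiazomethane (MeOH/toluene, rt) should give ethyl (4R,5E,8R)-3-methoxy-4,6,8-trimethyl-16-phenylhexadeca-2,5-dienoate F3. Co(acac)2, O2 and Et3SiH should then give ethyl (4R,8R)-3-methoxy-4,6,8-trimethyl-16-phenyl-6-[(triethylsilyl)peroxy]hexadec-2-enoate F4. TBAF buffered with acetic acid frees ethyl (4R,8R)-6-hydroperoxy-3-methoxy-4,6,8-trimethyl-16-phenylhexadec-2-enoate F5. Et2NH in CF3CH2OH should close it by intramolecular oxa-Michael addition (6-exo-trig), and after separation of the 6R epimer the route comes back at 22.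

3. Step 10. The α-stereocentre of the β,γ-unsaturated aldehyde may epimerize, and the C3=C4 double bond may move into conjugation before or during the Lewis-acid homologation. Alkyl migration may compete with hydride migration. Fallback: the aldehyde is avoided and C2–C3 is made by acylation. It sets out from 16. Oxidation with TEMPO (cat.) and PhI(OAc)2 in MeCN/H2O should give (2R,3E,6R)-2,4,6-trimethyl-14-phenyltetradec-3-enoic acid F6. Carbonyldiimidazole in THF converts it into 1-[(2R,3E,6R)-2,4,6-trimethyl-14-phenyltetradec-3-enoyl]-1H-imidazole F7. Mg(O2CCH2CO2Et)2 in THF at rt (Masamune–Brooks acylation with decarboxylation) then brings the route back at 19.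

**Further compounds**

F1 | step 12 | ethyl (4R,8R)-4,6,8-trimethyl-3-oxo-16-phenyl-6-[(triethylsilyl)peroxy]hexadecanoate (both C6 epimers) | CCOC(=O)CC(=O)[C@H](C)CC(C)(OO[Si](CC)(CC)CC)C[C@H](C)CCCCCCCCc1ccccc1
F2 | step 12 | ethyl 2-[(3S,4R,6S)-3-hydroxy-4,6-dimethyl-6-[(R)-2-methyl-10-phenyldecyl]-1,2-dioxan-3-yl]acetate | C[C@H](CCCCCCCCc1ccccc1)C[C@@]1(C)C[C@@H](C)[C@](O)(CC(=O)OCC)OO1
F3 | step 11 | ethyl (4R,5E,8R)-3-methoxy-4,6,8-trimethyl-16-phenylhexadeca-2,5-dienoate (C2=C3 geometry not fixed) | CCOC(=O)C=C(OC)[C@H](C)/C=C(\C)C[C@H](C)CCCCCCCCc1ccccc1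
F4 | step 11 | ethyl (4R,8R)-3-methoxy-4,6,8-trimethyl-16-phenyl-6-[(triethylsilyl)peroxy]hexadec-2-enoate (both C6 epimers) | CCOC(=O)C=C(OC)[C@H](C)CC(C)(OO[Si](CC)(CC)CC)C[C@H](C)CCCCCCCCc1ccccc1
F5 | step 11 | ethyl (4R,8R)-6-hydroperoxy-3-methoxy-4,6,8-trimethyl-16-phenylhexadec-2-enoate (both C6 epimers) | CCOC(=O)C=C(OC)[C@H](C)CC(C)(OO)C[C@H](C)CCCCCCCCc1ccccc1
F6 | step 10 | (2R,3E,6R)-2,4,6-trimethyl-14-phenyltetradec-3-enoic acid | C[C@@H](C(=O)O)/C=C(\C)C[C@H](C)CCCCCCCCc1ccccc1
F7 | step 10 | 1-[(2R,3E,6R)-2,4,6-trimethyl-14-phenyltetradec-3-enoyl]-1H-imidazole | C[C@@H](C(=O)n1ccnc1)/C=C(\C)C[C@H](C)CCCCCCCCc1ccccc1
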